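Remark on the chemistry: "phenylethyl" is read as 2-phenylethyl, as the SMILES (O–CH2–CH2–C6H5) shows. The molecule has no stereocentre and no double-bond geometry, so nothing stereochemical has to be set. The acyl chain is numbered C1 (carbonyl) to C26 (methyl).

Compound numbers used throughout: 1 undec-10-enoic acid; 2 2-phenylethanol; 3 2-phenylethyl undec-10-enoate; 4 2-phenylethyl 10-oxodecanoate (formed and consumed in the flask); 5 10-oxo-10-(2-phenylethoxy)decanoic acid; 6 octadecanoic acid; 7 2-phenylethyl hexacosanoate (target).

## The problem

Compound 7 is an achiral wax ester of an unbranched C26 acid with 2-phenylethanol. Its only ring is the monosubstituted benzene ring of the alcohol part, and that ring comes ready-made. The ester C1–O bond is trivial to form. The difficulty lies in the acyl chain: C2 to C26 is one unbranched row of 24 methylene groups and a methyl group, with no functional group between C1 and C26 to serve as a handle. Chains of this length lie outside the commodity fatty acid pool, and homologous wax esters (C24, C25, C28) cannot be separated from 7 by crystallisation or ordinary chromatography. The carbon count must therefore be fixed exactly by the way the chain is joined, from fragments that are single homologues.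

The feature that makes the key step possible is that C2–C26 is saturated and unbranched, so every inner bond joins two primary CH2 carbons of the same kind. The C9–C10 bond divides the chain into C1–C9, ending in the ester carbonyl C1, and the heptadecyl piece C10–C26. Each half is the primary radical left when a cheap carboxylic acid loses its carboxyl group, so the bond can be made by joining two carbons of like polarity that both begin as carboxylates.

The benzene ring carries no donor group and sits two carbons from the ester oxygen (a homobenzylic, not benzylic, C–O bond). It should therefore tolerate an anode and a hydrogenation catalyst. The groups that will not survive rough treatment are the ester (organometallics, free alkoxide in an alcohol, strong base with elimination to styrene) and the ring towards exhaustive oxidants such as RuO4.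

## Retrosynthesis

**7 to 5 + 6.** The C9–C10 bond is cut homolytically, and each radical is traced back to a carboxylic acid with one more carbon: the half-ester 5 (C1–C9 plus a carboxyl carbon) and the fatty acid 6 (C10–C26 plus a carboxyl carbon). A cut nearer C1 would pair a short half-ester with a fatty acid of 22 to 24 carbons, which is hardly easier to obtain than the whole chain. At C9–C10 both halves come from the cheapest part of the oleochemical pool. The precursors are an 18-carbon acid and an 18-carbon half-ester, against a 34-carbon product. The forward reaction must generate both primary radicals together and let them combine, in the presence of the ester and the benzene ring, with both carboxyl groups expelled. Carrying the 2-phenylethyl ester through this step, instead of a simple alkyl ester to be exchanged later, lets the key step end at 7 itself.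

**5 to 3, through 4.** The free carboxyl carbon of 5 is read as the inner carbon of a terminal alkene, so the cut is the C10=C11 double bond of 3, with the aldehyde 4 as the stage in between. The obvious neighbour is half-esterification of the symmetrical ten-carbon diacid, which is statistical. In 3 the two chain ends are different from the outset, so no statistical step precedes a coupling that is statistical by nature. The forward reaction must cleave the alkene without touching the benzene ring and carry the new terminus to the acid.

**3 to 1 + 2.** The ester C–O bond is cut to give the commodity acid 1 and the commodity alcohol 2. The forward reaction is a plain acid-catalysed esterification that must leave the terminal double bond where it is.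

## Roads not taken

Alternative 1: The cut is the ester C1–O bond, and the forward key step is esterification of hexacosanoic acid A1 with 2. This is the route most chemists would draw first, and it is one step if A1 is accepted as a starting material. It is not a commodity, though: it comes from waxes together with neighbouring homologues, or it has to be built. The one hard feature of 7, the 26-carbon chain, is then bought rather than made. The chosen plan builds the chain and delivers the ester in the same step from C18 and C11 commodity acids.

Alternative 2: The cut is C8–C9, and the forward key step is an alkyl–alkyl Grignard coupling catalysed by Li2CuCl4. Octadecylmagnesium bromide A3 would displace bromide from 2-phenylethyl 8-bromooctanoate A2. A carbanion must then work next to the ester, where 1,2-addition to the carbonyl and base-induced loss of styrene compete. Both partners have first to be made from halides, and the Grignard formation from a long-chain bromide brings Wurtz dimer. The anodic union uses the native carboxyl groups of the fatty acid pool as traceless activating groups, in a protic medium that the ester tolerates.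

Alternative 3: The cut is C11–C12, with a triple bond as the temporary handle. The dilithium salt of undec-10-ynoic acid A4 would be alkylated with 1-bromopentadecane A5 to hexacos-10-ynoic acid A6. Hydrogenation would then give A1 and esterification with 2 would give 7. This needs two equivalents of a strong base, an odd-numbered C15 bromide that is not a commodity, and two steps after the coupling whose only job is to erase the alkyne and attach the alcohol. In the chosen plan nothing has to be erased, since the activating groups leave during the coupling itself.

Key step: step 3

## Route

Step 1
Reactants: 1 undec-10-enoic acid (1.05 equiv); 2 2-phenylethanol
Product: 3 2-phenylethyl undec-10-enoate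
Conditions: TsOH·H2O (2 mol%), toluene, reflux, Dean–Stark trap
Reagents that add atoms: none
Why: Fischer esterification driven to completion by azeotropic removal of water; the unhindered acid 1 and the primary alcohol 2 should react cleanly, and an isolated terminal alkene is inert to catalytic sulfonic acid in toluene.

Step 2
Reactants: 3 2-phenylethyl undec-10-enoate
Product: 5 10-oxo-10-(2-phenylethoxy)decanoic acid, via 2-phenylethyl 10-oxodecanoate 4 (not isolated)
Conditions: O3 (1.05 equiv, metered), MeCN/H2O 9:1, 0 °C; then NaClO2, NaH2PO4, H2O, 0 °C to rt
Reagents that add atoms: ozone, [O-][O+]=O; water, O; sodium chlorite, [Na+].[O-]Cl=O
Why: Ozonolysis in aqueous acetonitrile, where water traps the carbonyl oxide and the hydroxy hydroperoxide falls apart to aldehyde 4 and H2O2, followed in the same flask by Pinnick oxidation, with the H2O2 from the first stage acting as hypochlorite scavenger. A monosubstituted benzene ring reacts with ozone far more slowly than a terminal alkene, so metered ozone should leave the ring and the ester untouched.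

Step 3
Reactants: 5 10-oxo-10-(2-phenylethoxy)decanoic acid; 6 octadecanoic acid (4 equiv)
Product: 7 2-phenylethyl hexacosanoate
Conditions: KOH (0.1 equiv per CO2H), MeOH with light petroleum (bp 60–80 °C) as co-solvent, 45–50 °C, undivided cell, smooth Pt anode and Pt cathode, constant current ca. 0.2 A cm−2, ca. 1.1 F per mol of acid, stopped while still weakly acidic
Reagents that add atoms: none
Why: Mixed Kolbe electrolysis: at the platinum anode the carboxylates of 5 and 6 each lose one electron and CO2, giving the primary radicals •CH2(CH2)7CO2CH2CH2Ph (C9) and CH3(CH2)15CH2• (C10) at high local concentration, and these combine next to the electrode to form the C9–C10 bond. At the cathode methanol is reduced to H2, and the methoxide formed there regenerates carboxylate from free acid, so only a tenth of the acid needs to be neutralised at the start. The closest known reaction type is the crossed Kolbe coupling of a fatty acid with an alkyl hydrogen alkanedioate, the classical anodic way to lengthen a fatty ester chain. No ring is closed and no stereocentre is formed. The step needs cross-coupling over homo-coupling, which is statistical: with a fourfold excess of cheap 6, four of five radicals from 5 should meet a heptadecyl radical if the two react alike, and the two symmetrical co-products differ from 7 by one ester group more or less, so they separate by polarity. It needs one-electron over two-electron oxidation, which is secured because both radicals are primary and unstabilised, and because a smooth Pt anode is used at high current density in weakly acidic methanol free of foreign anions. It also needs the 2-phenylethyl ester to survive: the benzene ring has no donor substituent and lies outside the carboxylate layer on the anode, the O–CH2 bond is homobenzylic, and stopping the current while free acid remains leaves no methoxide for ester exchange.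

## Compound list

1 | undec-10-enoic acid | C=CCCCCCCCCC(=O)O | starting material
2 | 2-phenylethanol | OCCc1ccccc1 | starting material
3 | 2-phenylethyl undec-10-enoate | C=CCCCCCCCCC(=O)OCCc1ccccc1 | intermediate
4 | 2-phenylethyl 10-oxodecanoate | O=CCCCCCCCCC(=O)OCCc1ccccc1 | intermediate (not isolated)
5 | 10-oxo-10-(2-phenylethoxy)decanoic acid | OC(=O)CCCCCCCCC(=O)OCCc1ccccc1 | intermediate
6 | octadecanoic acid | CCCCCCCCCCCCCCCCCC(=O)O | starting material
7 | 2-phenylethyl hexacosanoate | CCCCCCCCCCCCCCCCCCCCCCCCCC(=O)OCCc1ccccc1 | target

## Step count and risk

Total step count: 3. Longest linear sequence: 3 steps (1 to 3 to 5 to 7); compound 6 enters in step 3 as purchased.

**Step 3 (key step).** The most likely failures are these: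
- stalling of the current when waxy products coat the anode, since the C34 products are barely soluble in methanol;
- loss of 5 to homo-coupling, which is inherent in the statistics;
- ester exchange with the solvent if the electrolysis is run on until the medium turns alkaline;
- further oxidation of the radicals to cations, which would divert material to ethers and alkenes.

The hydrocarbon co-solvent, periodic reversal of polarity and the early stop are meant to meet the first and third. The fallback leaves the electrochemical union altogether. It sets out from 3, which undergoes olefin cross-metathesis with heptadec-1-ene (C=CCCCCCCCCCCCCCCC, 3 equiv; second-generation Grubbs catalyst, CH2Cl2, 40 °C, ethene swept out) to give 2-phenylethyl (E)-hexacos-10-enoate F1; the double-bond geometry is of no consequence. Hydrogenation (H2, Pd/C, EtOAc, rt) then saturates C10=C11 and comes back to the route at 7. The homobenzylic ester C–O bond should be inert to hydrogenolysis.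

**Step 2.** The most likely failure is over-oxidation: attack of ozone on the benzene ring once the alkene is used up, if the gas is not metered. A second risk is incomplete breakdown of the peroxidic species before the chlorite stage, which would leave the oxidation to the acid unfinished. The fallback avoids the alkene cleavage. It sets out from 2, which is added slowly with pyridine to decanedioyl dichloride (ClC(=O)CCCCCCCCC(=O)Cl, 3 equiv, CH2Cl2, 0 °C), so that each alcohol molecule meets an excess of the diacid chloride and gives 2-phenylethyl 10-chloro-10-oxodecanoate F2. Aqueous pyridine in THF then hydrolyses the remaining acyl chloride. The route is rejoined at 5 after separation from the symmetrical diacid and diester by polarity.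

**Step 1.** The most likely failure is acid-promoted migration of the terminal double bond towards the chain on long heating. After cleavage and coupling this would show up as a chain-shortened homologue that cannot be removed. Self-etherification of the alcohol and incomplete conversion are lesser risks. The fallback forms the other ester bond under non-acidic conditions. It sets out from 1, whose caesium salt (Cs2CO3, DMF, rt) is alkylated at oxygen by (2-bromoethyl)benzene (BrCCc1ccccc1) in an SN2 reaction, and comes back to the route at 3. It makes no new compound (F0).

## Further compounds

F1 | step 3 | 2-phenylethyl (E)-hexacos-10-enoate | CCCCCCCCCCCCCCC/C=C/CCCCCCCCC(=O)OCCc1ccccc1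
F2 | step 2 | 2-phenylethyl 10-chloro-10-oxodecanoate | ClC(=O)CCCCCCCCC(=O)OCCc1ccccc1
F0 | step 1 | none | none
A1 | alternative 1 | hexacosanoic acid | CCCCCCCCCCCCCCCCCCCCCCCCCC(=O)O
A2 | alternative 2 | 2-phenylethyl 8-bromooctanoate | BrCCCCCCCC(=O)OCCc1ccccc1
A3 | alternative 2 | octadecylmagnesium bromide | CCCCCCCCCCCCCCCCCC[Mg]Br
A4 | alternative 3 | undec-10-ynoic acid | C#CCCCCCCCCC(=O)O
A5 | alternative 3 | 1-bromopentadecane | CCCCCCCCCCCCCCCBr
A6 | alternative 3 | hexacos-10-ynoic acid | CCCCCCCCCCCCCCCC#CCCCCCCCCC(=O)O
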